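**Retrosynthetic overview**

1. Numbering used in the text: carbinol bridgehead C1, C2 (aryl), O3, C4, bridgehead C5 (H), C6 (aryl), O7, C8; ring A = C1/C2/O3/C4/C5, ring B = C5/C6/O7/C8/C1; the target is 2-exo, 6-endo.
2. Ring A is closed last: the C1–C2 bond comes from a Norrish–Yang photocyclisation of oxolan-3-one 12 (ketone at C1, veratryl ether on C4–O3), which sets C1 and C2.
3. Ring B comes from ring contraction (seven to five) of a 2-aryl-4,5-dihydro-1,3-dioxepine: the C5–C6 bond forms, and the enol carbon C4 with its oxygen O3 leave the ring as the formyl group and later become ring-A atoms.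
4. Enabling feature: in ring B the ArCH carbon C6 (bonded to O7) is next to C5, which carries the exocyclic C4–O3 unit. O7–C6(Ar)–C5–C4=O is therefore an aldol retron, and its oxocarbenium half (C6=O7+) and enol half (C4=C5) are both stored in one cyclic vinyl acetal. The 2,3-cis isomer (later the endo aryl group) is the kinetic product.
5. Dioxepinol 5 comes from desymmetrisation of meso-epoxide 4 (veratraldehyde + cis-butenediol); its carbinol centre relays chirality to C5/C6 and is then oxidised away. Ring order: dioxepine (temporary) → ring B → ring A.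

Key step: step 5

Remark: the given SMILES corresponds to (1S,2R,5R,6R), with the 2-aryl group exo and the 6-aryl group endo on the cis-fused bicycle; the route is planned for this isomer.
Remark: compounds 3–6 are carried as mixtures of epimers at the acetal carbon, which is planarised in step 5; the sense of induction in step 3 is extrapolated from carbocyclic meso-epoxides.

**Route**

Step 1
Reactants: 1 3,4-dimethoxybenzaldehyde; 2 (Z)-but-2-ene-1,4-diol
Product: 3 2-(3,4-dimethoxyphenyl)-4,7-dihydro-1,3-dioxepine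
Conditions: p-TsOH (cat.), benzene, reflux, Dean–Stark
Reagents that add atoms: none
Why: Acid-catalysed acetalisation with azeotropic removal of water, in which the cis-diol closes the seven-membered cyclic acetal readily and no stereocentre of consequence is formed.

Step 2
Reactants: 3 2-(3,4-dimethoxyphenyl)-4,7-dihydro-1,3-dioxepine
Product: 4 4-(3,4-dimethoxyphenyl)-3,5,8-trioxabicyclo[5.1.0]octane (meso, cis-fused epoxide, both orientations of the aryl group)
Conditions: mCPBA, CH2Cl2, 0 °C → rt
Reagents that add atoms: 3-chloroperoxybenzoic acid (mCPBA), OOC(=O)c1cccc(Cl)c1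
Why: Prilezhaev epoxidation of the cis ring alkene should give the meso epoxide, and either orientation relative to the aryl group is acceptable because the acetal carbon is planarised in step 5.

Step 3
Reactants: 4 4-(3,4-dimethoxyphenyl)-3,5,8-trioxabicyclo[5.1.0]octane
Product: 5 (5S)-2-(3,4-dimethoxyphenyl)-4,5-dihydro-1,3-dioxepin-5-ol (both C2 epimers)
Conditions: (R)-2-(pyrrolidin-1-ylmethyl)pyrrolidine, n-BuLi, THF, 0 °C → rt; then H2O
Reagents that add atoms: none
Why: Enantioselective epoxide-to-allylic-alcohol rearrangement (syn β-elimination of a meso-epoxide by a chiral lithium amide), in which the base removes one of the two enantiotopic OCH2 protons and so sets the carbinol centre; the (R)-amide is chosen by analogy with the known sense of this base on cyclohexene oxide, the descriptor being inverted here because OCH2 outranks CH=.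

Step 4
Reactants: 5 (5S)-2-(3,4-dimethoxyphenyl)-4,5-dihydro-1,3-dioxepin-5-ol
Product: 6 tert-butyl{[(5S)-2-(3,4-dimethoxyphenyl)-4,5-dihydro-1,3-dioxepin-5-yl]oxy}diphenylsilane
Conditions: TBDPSCl, imidazole, DMF, rt
Reagents that add atoms: tert-butyl(chloro)diphenylsilane (TBDPSCl), CC(C)(C)[Si](Cl)(c1ccccc1)c1ccccc1
Why: Base-mediated O-silylation with a silyl chloride, so that no Lewis acid touches the vinyl acetal, installs a bulky, non-migrating and non-leaving group on the relay oxygen without touching the carbinol centre.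

Step 5
Reactants: 6 tert-butyl{[(5S)-2-(3,4-dimethoxyphenyl)-4,5-dihydro-1,3-dioxepin-5-yl]oxy}diphenylsilane
Product: 8 [(2R,3R,4S)-4-[(tert-butyldiphenylsilyl)oxy]-2-(3,4-dimethoxyphenyl)oxolan-3-yl]methanol, via oxolane-3-carbaldehyde 7 (not isolated)
Conditions: TMSOTf (10 mol%), CH2Cl2, −78 °C; Et3N; then NaBH4, MeOH, −78 → 0 °C
Reagents that add atoms: none
Why: TMSOTf silylates the enol-ether oxygen of the vinyl acetal, the acetal C–O bond ionises to an aryl-stabilised oxocarbenium ion that stays tethered through O–CH2 to a (Z)-silyl enol ether, and the two recombine by Mukaiyama-type aldol C–C bond formation (net 1,3-shift of the acetal carbon from O to C), after which NaBH4 reduces the aldehyde in the same flask before it can epimerise or lose silanol. The closest known reaction type is the Lewis acid-induced ring contraction of 4,5-dihydro-1,3-dioxepines to 2,3-cis-tetrahydrofuran-3-carbaldehydes. The oxolane closes in a 5-(enolexo)-endo-trig mode, the enol carbon attacking the oxocarbenium carbon within the ion pair. The new centre at C3 is controlled by the silyloxy-bearing carbon, whose hydrogen eclipses the Z-enol double bond to avoid A(1,3) strain so that the tether reaches only the face that puts the formyl group trans to OTBDPS; the new centre at C2 is set kinetically, the compact closure at −78 °C giving the 2,3-cis (aryl cis to formyl) isomer. The step needs ionisation of the acetal and not of the allylic C–O bond, which the electron-rich dimethoxyphenyl group and the non-leaving silyl ether secure, and it needs the kinetic cis product to survive, which the low temperature, the amine quench and the in-flask reduction secure. Both acetal epimers of 6 converge on 8 because the acetal carbon is planarised.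

Step 6
Reactants: 8 [(2R,3R,4S)-4-[(tert-butyldiphenylsilyl)oxy]-2-(3,4-dimethoxyphenyl)oxolan-3-yl]methanol; 9 4-(bromomethyl)-1,2-dimethoxybenzene
Product: 10 (2R,3R,4S)-4-[(tert-butyldiphenylsilyl)oxy]-2-(3,4-dimethoxyphenyl)-3-{[(3,4-dimethoxyphenyl)methoxy]methyl}oxolane
Conditions: NaH, Bu4NI (cat.), THF, 0 °C → rt
Reagents that add atoms: none
Why: Williamson etherification of the primary alkoxide with a reactive benzylic bromide should proceed without silyl migration from the bulky, trans-disposed secondary TBDPS ether and without touching any stereocentre.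

Step 7
Reactants: 10 (2R,3R,4S)-4-[(tert-butyldiphenylsilyl)oxy]-2-(3,4-dimethoxyphenyl)-3-{[(3,4-dimethoxyphenyl)methoxy]methyl}oxolane
Product: 11 (3S,4S,5R)-5-(3,4-dimethoxyphenyl)-4-{[(3,4-dimethoxyphenyl)methoxy]methyl}oxolan-3-ol
Conditions: TBAF, THF, rt
Reagents that add atoms: none
Why: Fluoride-induced silyl ether cleavage is non-acidic and leaves both benzylic ethers and the acid-labile cis-2-aryl oxolane untouched.

Step 8
Reactants: 11 (3S,4S,5R)-5-(3,4-dimethoxyphenyl)-4-{[(3,4-dimethoxyphenyl)methoxy]methyl}oxolan-3-ol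
Product: 12 (4R,5R)-5-(3,4-dimethoxyphenyl)-4-{[(3,4-dimethoxyphenyl)methoxy]methyl}oxolan-3-one
Conditions: Dess–Martin periodinane, pyridine, CH2Cl2, 0 °C
Reagents that add atoms: none
Why: Dess–Martin oxidation under buffered, non-enolising conditions should give the ketone without epimerising the α-centre (cis to the aryl group) or causing β-alkoxy elimination, and it removes the relay stereocentre after it has done its work.

Step 9
Reactants: 12 (4R,5R)-5-(3,4-dimethoxyphenyl)-4-{[(3,4-dimethoxyphenyl)methoxy]methyl}oxolan-3-one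
Product: 13 (+)-gmelinol, (1S,2R,5R,6R)-2,6-bis(3,4-dimethoxyphenyl)-3,7-dioxabicyclo[3.3.0]octan-1-ol
Conditions: hν (medium-pressure Hg lamp, Pyrex), degassed benzene, rt
Reagents that add atoms: none
Why: Norrish–Yang (type II) photocyclisation, in which the excited ketone abstracts a benzylic δ-hydrogen of the veratryl ether (the γ-atom is oxygen, so no γ-hydrogen competes) and the 1,5-biradical closes the second oxolane; the new ring can only be cis-fused, which places OH cis to the ring-fusion hydrogen, and the aryl group should take the exo position away from the concave face that already holds the endo aryl group.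

**Compound list**

1 | 3,4-dimethoxybenzaldehyde (veratraldehyde) | COc1ccc(C=O)cc1OC | starting material
2 | (Z)-but-2-ene-1,4-diol | OC/C=C\CO | starting material
3 | 2-(3,4-dimethoxyphenyl)-4,7-dihydro-1,3-dioxepine | COc1ccc(C2OCC=CCO2)cc1OC | intermediate
4 | 4-(3,4-dimethoxyphenyl)-3,5,8-trioxabicyclo[5.1.0]octane (meso, cis-fused epoxide, acetal carbon undefined) | COc1ccc(C2OC[C@H]3O[C@H]3CO2)cc1OC | intermediate
5 | (5S)-2-(3,4-dimethoxyphenyl)-4,5-dihydro-1,3-dioxepin-5-ol (both C2 epimers) | COc1ccc(C2OC[C@@H](O)C=CO2)cc1OC | intermediate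
6 | tert-butyl{[(5S)-2-(3,4-dimethoxyphenyl)-4,5-dihydro-1,3-dioxepin-5-yl]oxy}diphenylsilane (both C2 epimers) | COc1ccc(C2OC[C@@H](O[Si](c3ccccc3)(c3ccccc3)C(C)(C)C)C=CO2)cc1OC | intermediate
7 | (2R,3R,4S)-4-[(tert-butyldiphenylsilyl)oxy]-2-(3,4-dimethoxyphenyl)oxolane-3-carbaldehyde (not isolated) | COc1ccc([C@@H]2OC[C@@H](O[Si](c3ccccc3)(c3ccccc3)C(C)(C)C)[C@@H]2C=O)cc1OC | intermediate
8 | [(2R,3R,4S)-4-[(tert-butyldiphenylsilyl)oxy]-2-(3,4-dimethoxyphenyl)oxolan-3-yl]methanol | COc1ccc([C@@H]2OC[C@@H](O[Si](c3ccccc3)(c3ccccc3)C(C)(C)C)[C@@H]2CO)cc1OC | intermediate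
9 | 4-(bromomethyl)-1,2-dimethoxybenzene (3,4-dimethoxybenzyl bromide) | COc1ccc(CBr)cc1OC | starting material
10 | (2R,3R,4S)-4-[(tert-butyldiphenylsilyl)oxy]-2-(3,4-dimethoxyphenyl)-3-{[(3,4-dimethoxyphenyl)methoxy]methyl}oxolane | COc1ccc([C@@H]2OC[C@@H](O[Si](c3ccccc3)(c3ccccc3)C(C)(C)C)[C@@H]2COCc2ccc(OC)c(OC)c2)cc1OC | intermediate
11 | (3S,4S,5R)-5-(3,4-dimethoxyphenyl)-4-{[(3,4-dimethoxyphenyl)methoxy]methyl}oxolan-3-ol | COc1ccc([C@@H]2OC[C@@H](O)[C@@H]2COCc2ccc(OC)c(OC)c2)cc1OC | intermediate
12 | (4R,5R)-5-(3,4-dimethoxyphenyl)-4-{[(3,4-dimethoxyphenyl)methoxy]methyl}oxolan-3-one | COc1ccc([C@@H]2OCC(=O)[C@@H]2COCc2ccc(OC)c(OC)c2)cc1OC | intermediate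
13 | (+)-gmelinol, (1S,2R,5R,6R)-2,6-bis(3,4-dimethoxyphenyl)-3,7-dioxabicyclo[3.3.0]octan-1-ol | COc1ccc([C@H]2OC[C@@H]3[C@H](c4ccc(OC)c(OC)c4)OC[C@]23O)cc1OC | target

**Step count**

Total steps: 9. Longest linear sequence: 9 steps (1/2 → 13).

**Steps most likely to fail, with fallbacks**

Step 5 (key step). What may go wrong: the kinetic 2,3-cis isomer may be eroded by retro-aldol re-closure to the trans aldehyde, the facial relay from the silyloxy-bearing carbon may be weak (which lowers the enantiomeric purity once that centre is oxidised away), or the allylic C–O bond may ionise in a Ferrier-type process. The fallback builds the same cis-oxolanone by auxiliary-controlled aldol chemistry; it sets out from 9 and 1 and comes back at 12. Monoalkylation of excess propane-1,3-diol with 9 (NaH, THF) should give 3-[(3,4-dimethoxyphenyl)methoxy]propan-1-ol F1. Oxidation (TEMPO, PhI(OAc)2, MeCN/H2O) should give 3-[(3,4-dimethoxyphenyl)methoxy]propanoic acid F2. Acylation of lithiated (R)-4-benzyl-1,3-oxazolidin-2-one with the pivaloyl mixed anhydride should give (4R)-4-benzyl-3-{3-[(3,4-dimethoxyphenyl)methoxy]propanoyl}-1,3-oxazolidin-2-one F3. An Evans boron aldol reaction (Bu2BOTf, i-Pr2NEt, CH2Cl2, −78 °C) with 1 should give the syn adduct (4R)-4-benzyl-3-[(2R,3R)-3-(3,4-dimethoxyphenyl)-2-{[(3,4-dimethoxyphenyl)methoxy]methyl}-3-hydroxypropanoyl]-1,3-oxazolidin-2-one F4, whose syn relationship becomes the 2,3-cis relationship of the oxolane. Transamination (Me3Al, MeNHOMe·HCl) should give (2R,3R)-3-(3,4-dimethoxyphenyl)-2-{[(3,4-dimethoxyphenyl)methoxy]methyl}-3-hydroxy-N-methoxy-N-methylpropanamide F5. Chloromethyllithium (ICH2Cl, MeLi·LiBr, THF, −78 °C) should give (3R,4R)-1-chloro-4-(3,4-dimethoxyphenyl)-3-{[(3,4-dimethoxyphenyl)methoxy]methyl}-4-hydroxybutan-2-one F6. Intramolecular Williamson etherification (K2CO3, MeCN, 0 °C, 5-exo-tet) should then close oxolan-3-one 12.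

Step 3. What may go wrong: the chiral amide may discriminate poorly between the enantiotopic protons of this dioxa-bicyclic epoxide, or may select with the opposite sense. The fallback separates isomerisation from resolution; it sets out from 4 and comes back at 5. Isomerisation with an achiral amide base (LiNEt2, Et2O/THF, rt) should give racemic 2-(3,4-dimethoxyphenyl)-4,5-dihydro-1,3-dioxepin-5-ol F7. Lipase-catalysed kinetic resolution (Amano PS or CAL-B, vinyl acetate, t-BuOMe) should acetylate one enantiomer, taken here as the (5R)-alcohol, to (5R)-2-(3,4-dimethoxyphenyl)-4,5-dihydro-1,3-dioxepin-5-yl acetate F8, leaving the (5S)-alcohol 5; the configuration would be assigned by Mosher analysis before going on.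

Step 9. What may go wrong: α-cleavage of the α-alkoxy ketone (Norrish type I), quenching of the excited ketone by the electron-rich arenes, or epimerisation of the α-centre during long irradiation. The fallback forms ring A by ionic chemistry; it sets out from 12 and comes back at 13. Wittig olefination of 12 with the ylide from (3,4-dimethoxybenzyl)triphenylphosphonium bromide (NaHMDS, THF, −78 °C) should give (2R,3R)-2-(3,4-dimethoxyphenyl)-3-{[(3,4-dimethoxyphenyl)methoxy]methyl}-4-[(3,4-dimethoxyphenyl)methylidene]oxolane F9 as an E/Z mixture. DDQ (CH2Cl2, pH 7 buffer) should remove the 3,4-dimethoxybenzyl ether to give [(2R,3R)-2-(3,4-dimethoxyphenyl)-4-[(3,4-dimethoxyphenyl)methylidene]oxolan-3-yl]methanol F10. Epoxidation from the face opposite to the hydroxymethyl and aryl groups (DMDO, acetone, −20 °C) should give [(3S,6R,7R)-2,6-bis(3,4-dimethoxyphenyl)-1,5-dioxaspiro[2.4]heptan-7-yl]methanol F11. Catalytic CSA (CH2Cl2, −40 °C) should then trigger 5-endo opening of the epoxide at its benzylic carbon by the primary hydroxyl, giving 13 with the tertiary OH on the convex face. Both alkene isomers should converge, because the opening has benzylic cation character and closes to the exo-aryl ring.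

**Further compounds**

F1 | step 5 | 3-[(3,4-dimethoxyphenyl)methoxy]propan-1-ol | COc1ccc(COCCCO)cc1OC
F2 | step 5 | 3-[(3,4-dimethoxyphenyl)methoxy]propanoic acid | COc1ccc(COCCC(O)=O)cc1OC
F3 | step 5 | (4R)-4-benzyl-3-{3-[(3,4-dimethoxyphenyl)methoxy]propanoyl}-1,3-oxazolidin-2-one | O=C1OC[C@@H](Cc2ccccc2)N1C(=O)CCOCc1ccc(OC)c(OC)c1
F4 | step 5 | (4R)-4-benzyl-3-[(2R,3R)-3-(3,4-dimethoxyphenyl)-2-{[(3,4-dimethoxyphenyl)methoxy]methyl}-3-hydroxypropanoyl]-1,3-oxazolidin-2-one | O=C1OC[C@@H](Cc2ccccc2)N1C(=O)[C@H](COCc1ccc(OC)c(OC)c1)[C@@H](O)c1ccc(OC)c(OC)c1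
F5 | step 5 | (2R,3R)-3-(3,4-dimethoxyphenyl)-2-{[(3,4-dimethoxyphenyl)methoxy]methyl}-3-hydroxy-N-methoxy-N-methylpropanamide | CON(C)C(=O)[C@H](COCc1ccc(OC)c(OC)c1)[C@@H](O)c1ccc(OC)c(OC)c1
F6 | step 5 | (3R,4R)-1-chloro-4-(3,4-dimethoxyphenyl)-3-{[(3,4-dimethoxyphenyl)methoxy]methyl}-4-hydroxybutan-2-one | ClCC(=O)[C@H](COCc1ccc(OC)c(OC)c1)[C@@H](O)c1ccc(OC)c(OC)c1
F7 | step 3 | racemic 2-(3,4-dimethoxyphenyl)-4,5-dihydro-1,3-dioxepin-5-ol | COc1ccc(C2OCC(O)C=CO2)cc1OC
F8 | step 3 | (5R)-2-(3,4-dimethoxyphenyl)-4,5-dihydro-1,3-dioxepin-5-yl acetate | COc1ccc(C2OC[C@H](OC(C)=O)C=CO2)cc1OC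
F9 | step 9 | (2R,3R)-2-(3,4-dimethoxyphenyl)-3-{[(3,4-dimethoxyphenyl)methoxy]methyl}-4-[(3,4-dimethoxyphenyl)methylidene]oxolane (E/Z mixture) | COc1ccc([C@@H]2OCC(=Cc3ccc(OC)c(OC)c3)[C@@H]2COCc2ccc(OC)c(OC)c2)cc1OC
F10 | step 9 | [(2R,3R)-2-(3,4-dimethoxyphenyl)-4-[(3,4-dimethoxyphenyl)methylidene]oxolan-3-yl]methanol (E/Z mixture) | COc1ccc([C@@H]2OCC(=Cc3ccc(OC)c(OC)c3)[C@@H]2CO)cc1OC
F11 | step 9 | [(3S,6R,7R)-2,6-bis(3,4-dimethoxyphenyl)-1,5-dioxaspiro[2.4]heptan-7-yl]methanol (both C2 epimers) | COc1ccc([C@@H]2OC[C@@]3(OC3c3ccc(OC)c(OC)c3)[C@@H]2CO)cc1OC
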